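**Retrosynthetic overview**

1. Target 23 ⇒ penta-MOM flavanone 22 (acetal cleavage last). Ring C ⇒ 2'-hydroxychalcone 21 by oxa-Michael closure through the only free ortho-phenol, which places the side chain at C8 and not C6. Chalcone ⇒ acetophenone 18 + aldehyde 20 (Claisen–Schmidt).
2. 18 ⇒ phenol 16 (ortho-C-acetylation) ⇒ 3-prenyl-dihydrocoumarin 13 + 2 MeMgBr. This builds the tertiary alcohol and unmasks the lactone oxygen as the one free phenol, the later O1.
3. 13 ⇒ 3-[(E)-but-2-enyl] lactone 11 (cross-metathesis) ⇒ key step: Ireland–Claisen [3,3] shift of the (R)-but-3-en-2-yl 3-arylpropanoate made from lactone 4. It forms the C2''–C3'' bond and sets C2'' by chirality transfer from purchased (R)-but-3-en-2-ol.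
4. Ring order: rings A and B are bought (5,7-dihydroxycoumarin, 2,4,6-trihydroxybenzaldehyde). The coumarin lactone is only a temporary ring (opened and re-closed in step 3, opened for good in step 5). Ring C is the only ring built and is formed last.

Assumption: (R)-but-3-en-2-ol is bought at ≥99% ee; C2 lies five bonds from the side-chain centre and cannot be biased by it, so it forms as an epimer pair that is separated as diastereomers on an achiral phase, the (2R) epimer being recycled.

**Route**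

Step 1
Reactants: 1 5,7-dihydroxy-2H-chromen-2-one; 2 chloromethyl methyl ether
Product: 3 5,7-bis(methoxymethoxy)-2H-chromen-2-one
Conditions: NaH (2.4 equiv), MOMCl (2.4 equiv), DMF, 0 °C → rt
Reagents that add atoms: chloromethyl methyl ether (MOMCl), COCCl
Why: Williamson-type O-alkylation of both phenoxides gives the bis-acetal, and the conjugated coumarin lactone is inert to these conditions.

Step 2
Reactants: 3 5,7-bis(methoxymethoxy)-2H-chromen-2-one
Product: 4 5,7-bis(methoxymethoxy)-3,4-dihydro-2H-chromen-2-one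
Conditions: H2 (3 bar), Pd/C (10 wt%), EtOAc, rt
Reagents that add atoms: none
Why: Heterogeneous catalytic hydrogenation saturates the conjugated C3=C4 bond without touching the arene or the aryl MOM ethers, and the aprotic solvent avoids lactone alcoholysis.

Step 3
Reactants: 4 5,7-bis(methoxymethoxy)-3,4-dihydro-2H-chromen-2-one; 5 (2R)-but-3-en-2-ol
Product: 11 (3R)-3-[(2E)-but-2-en-1-yl]-5,7-bis(methoxymethoxy)-3,4-dihydro-2H-chromen-2-one, via lithium phenoxide ester 6 (not isolated), via aryl silyl ether ester 7 (not isolated), via silyl ketene acetal 8 (not isolated), via rearranged silyl ester 9 (not isolated), via hydroxy acid 10 (not isolated)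
Conditions: 5, n-BuLi (1.0 equiv), THF, 0 °C, then 4; TMSCl (1.1 equiv), 0 °C; cannulated into LiN(i-Pr)2 (1.3 equiv), THF, −78 °C; TMSCl (1.5 equiv), −78 → 60 °C; aq. citric acid; crude + DCC, CH2Cl2, 0 °C → rt
Reagents that add atoms: (2R)-but-3-en-2-ol, C[C@@H](O)C=C
Why: Alkoxide opening of the aryl lactone followed by an Ireland–Claisen [3,3]-sigmatropic rearrangement, in which kinetic enolisation in THF puts CH2Ar cis to the allyloxy oxygen and the chair transition state with the carbinol methyl equatorial relays the (R)-carbinol centre to (R) at C-alpha (new C–C bond, E-alkene), after which DCC re-closes the lactone on the single free phenol; the enantiomer ratio equals the enolate ratio (about 95:5) and can be raised by recrystallising 13 or 18.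

Step 4
Reactants: 11 (3R)-3-[(2E)-but-2-en-1-yl]-5,7-bis(methoxymethoxy)-3,4-dihydro-2H-chromen-2-one; 12 2-methylbut-2-ene
Product: 13 (3R)-5,7-bis(methoxymethoxy)-3-(3-methylbut-2-en-1-yl)-3,4-dihydro-2H-chromen-2-one
Conditions: second-generation Grubbs catalyst RuCl2(=CHPh)(PCy3)(SIMes) (5 mol%), 2-methylbut-2-ene (excess), CH2Cl2, 40 °C, sealed tube
Reagents that add atoms: 2-methylbut-2-ene, CC=C(C)C
Why: Olefin cross-metathesis trims the crotyl terminus to the prenyl group with loss of but-2-ene, and it does not touch the C3 stereocentre.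

Step 5
Reactants: 13 (3R)-5,7-bis(methoxymethoxy)-3-(3-methylbut-2-en-1-yl)-3,4-dihydro-2H-chromen-2-one; 14 methylmagnesium bromide
Product: 16 2-[(2R)-2-(2-hydroxypropan-2-yl)-5-methylhex-4-en-1-yl]-3,5-bis(methoxymethoxy)phenol, via methyl ketone 15 (not isolated)
Conditions: MeMgBr (4 equiv), THF, −20 → 0 °C; aq. NH4Cl
Reagents that add atoms: methylmagnesium bromide, C[Mg]Br
Why: Double Grignard addition to the aryl lactone builds the tertiary alcohol and frees the lactone oxygen as the only unprotected phenol, and addition to the transient methyl ketone outruns enolisation so the (R) centre is kept.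

Step 6
Reactants: 16 2-[(2R)-2-(2-hydroxypropan-2-yl)-5-methylhex-4-en-1-yl]-3,5-bis(methoxymethoxy)phenol; 17 acetyl chloride
Product: 18 1-{2-hydroxy-3-[(2R)-2-(2-hydroxypropan-2-yl)-5-methylhex-4-en-1-yl]-4,6-bis(methoxymethoxy)phenyl}ethan-1-one
Conditions: EtMgBr (1.05 equiv), Et2O, 0 °C; solvent exchange to toluene; AcCl (1.0 equiv), rt; aq. NH4Cl
Reagents that add atoms: acetyl chloride, CC(=O)Cl
Why: Chelation-directed ortho-C-acylation of the bromomagnesium phenoxide in a non-coordinating solvent (Casnati–Sartori type Friedel–Crafts acylation) delivers the acetyl group to the only free carbon ortho to the free phenol and not to the carbon between the two MOM ethers.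

Step 7
Reactants: 19 2,4,6-trihydroxybenzaldehyde; 2 chloromethyl methyl ether
Product: 20 2,4,6-tris(methoxymethoxy)benzaldehyde
Conditions: NaH (3.5 equiv), MOMCl (3.5 equiv), DMF, 0 °C → rt
Reagents that add atoms: chloromethyl methyl ether (MOMCl), COCCl
Why: Williamson-type O-alkylation of all three phenoxides, the strong base overcoming the hydrogen bonding of the two ortho hydroxyls to the aldehyde.

Step 8
Reactants: 18 1-{2-hydroxy-3-[(2R)-2-(2-hydroxypropan-2-yl)-5-methylhex-4-en-1-yl]-4,6-bis(methoxymethoxy)phenyl}ethan-1-one; 20 2,4,6-tris(methoxymethoxy)benzaldehyde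
Product: 22 (2S)-8-[(2R)-2-(2-hydroxypropan-2-yl)-5-methylhex-4-en-1-yl]-5,7-bis(methoxymethoxy)-2-[2,4,6-tris(methoxymethoxy)phenyl]-2,3-dihydro-4H-chromen-4-one, via chalcone 21 (not isolated)
Conditions: KOH (50% aq., 10 equiv), EtOH, rt, 48 h; AcOH to pH 8, reflux, 24 h; preparative HPLC on silica separates 22 from its (2R) C2 epimer, which is recycled together with recovered 21 through the same buffered reflux
Reagents that add atoms: 2,4,6-tris(methoxymethoxy)benzaldehyde, O=Cc1c(OCOC)cc(OCOC)cc1OCOC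
Why: Claisen–Schmidt aldol condensation gives the (E)-chalcone and the acetate-buffered 6-endo oxa-Michael addition can only use the one free ortho-phenol, which fixes the side chain at C8; C2 forms without facial bias (about 1:1), and 22 is obtained by separating the two diastereomers while the (2R) epimer re-equilibrates through the chalcone.

Step 9
Reactants: 22 (2S)-8-[(2R)-2-(2-hydroxypropan-2-yl)-5-methylhex-4-en-1-yl]-5,7-bis(methoxymethoxy)-2-[2,4,6-tris(methoxymethoxy)phenyl]-2,3-dihydro-4H-chromen-4-one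
Product: 23 (2S)-5,7-dihydroxy-8-[(2R)-2-(2-hydroxypropan-2-yl)-5-methylhex-4-en-1-yl]-2-(2,4,6-trihydroxyphenyl)-2,3-dihydro-4H-chromen-4-one
Conditions: HCl (1 M in MeOH), 25 °C, monitored to completion; dilute with water, EtOAc extraction; C18 HPLC (MeCN–H2O, 0.1% HCO2H)
Reagents that add atoms: none
Why: Acid-catalysed transacetalisation removes the five aryl MOM groups as dimethoxymethane under dilute, base-free conditions chosen to be too mild to ionise the tertiary alcohol or to open ring C by the chalcone pathway, so neither stereocentre is touched.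

**Compound list**

1 | 5,7-dihydroxy-2H-chromen-2-one (5,7-dihydroxycoumarin) | O=C1C=Cc2c(O)cc(O)cc2O1 | starting material
2 | chloromethyl methyl ether (MOMCl) | COCCl | starting material
3 | 5,7-bis(methoxymethoxy)-2H-chromen-2-one | O=C1C=Cc2c(OCOC)cc(OCOC)cc2O1 | intermediate
4 | 5,7-bis(methoxymethoxy)-3,4-dihydro-2H-chromen-2-one | O=C1CCc2c(OCOC)cc(OCOC)cc2O1 | intermediate
5 | (2R)-but-3-en-2-ol | C[C@@H](O)C=C | starting material
6 | (2R)-but-3-en-2-yl 3-[2-hydroxy-4,6-bis(methoxymethoxy)phenyl]propanoate, present as its lithium phenoxide | C=C[C@@H](C)OC(=O)CCc1c(O)cc(OCOC)cc1OCOC | intermediate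
7 | (2R)-but-3-en-2-yl 3-[2,4-bis(methoxymethoxy)-6-(trimethylsilyloxy)phenyl]propanoate | C=C[C@@H](C)OC(=O)CCc1c(O[Si](C)(C)C)cc(OCOC)cc1OCOC | intermediate
8 | trimethyl{[(1E)-1-{[(2R)-but-3-en-2-yl]oxy}-3-[2,4-bis(methoxymethoxy)-6-(trimethylsilyloxy)phenyl]prop-1-en-1-yl]oxy}silane | C[Si](C)(C)O/C(O[C@H](C)C=C)=C/Cc1c(O[Si](C)(C)C)cc(OCOC)cc1OCOC | intermediate
9 | trimethylsilyl (2R,4E)-2-{[2,4-bis(methoxymethoxy)-6-(trimethylsilyloxy)phenyl]methyl}hex-4-enoate | C/C=C/C[C@H](Cc1c(O[Si](C)(C)C)cc(OCOC)cc1OCOC)C(=O)O[Si](C)(C)C | intermediate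
10 | (2R,4E)-2-{[2-hydroxy-4,6-bis(methoxymethoxy)phenyl]methyl}hex-4-enoic acid | C/C=C/C[C@H](Cc1c(O)cc(OCOC)cc1OCOC)C(=O)O | intermediate
11 | (3R)-3-[(2E)-but-2-en-1-yl]-5,7-bis(methoxymethoxy)-3,4-dihydro-2H-chromen-2-one | C/C=C/C[C@@H]1Cc2c(OCOC)cc(OCOC)cc2OC1=O | intermediate
12 | 2-methylbut-2-ene | CC=C(C)C | starting material
13 | (3R)-5,7-bis(methoxymethoxy)-3-(3-methylbut-2-en-1-yl)-3,4-dihydro-2H-chromen-2-one | CC(C)=CC[C@@H]1Cc2c(OCOC)cc(OCOC)cc2OC1=O | intermediate
14 | methylmagnesium bromide | C[Mg]Br | starting material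
15 | (3R)-3-{[2-hydroxy-4,6-bis(methoxymethoxy)phenyl]methyl}-6-methylhept-5-en-2-one, present as its bromomagnesium phenoxide | CC(C)=CC[C@H](Cc1c(O)cc(OCOC)cc1OCOC)C(C)=O | intermediate
16 | 2-[(2R)-2-(2-hydroxypropan-2-yl)-5-methylhex-4-en-1-yl]-3,5-bis(methoxymethoxy)phenol | CC(C)=CC[C@H](Cc1c(O)cc(OCOC)cc1OCOC)C(C)(C)O | intermediate
17 | acetyl chloride | CC(=O)Cl | starting material
18 | 1-{2-hydroxy-3-[(2R)-2-(2-hydroxypropan-2-yl)-5-methylhex-4-en-1-yl]-4,6-bis(methoxymethoxy)phenyl}ethan-1-one | CC(C)=CC[C@H](Cc1c(O)c(C(C)=O)c(OCOC)cc1OCOC)C(C)(C)O | intermediate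
19 | 2,4,6-trihydroxybenzaldehyde | O=Cc1c(O)cc(O)cc1O | starting material
20 | 2,4,6-tris(methoxymethoxy)benzaldehyde | O=Cc1c(OCOC)cc(OCOC)cc1OCOC | intermediate
21 | (2E)-1-{2-hydroxy-3-[(2R)-2-(2-hydroxypropan-2-yl)-5-methylhex-4-en-1-yl]-4,6-bis(methoxymethoxy)phenyl}-3-[2,4,6-tris(methoxymethoxy)phenyl]prop-2-en-1-one | CC(C)=CC[C@H](Cc1c(O)c(C(=O)/C=C/c2c(OCOC)cc(OCOC)cc2OCOC)c(OCOC)cc1OCOC)C(C)(C)O | intermediate
22 | (2S)-8-[(2R)-2-(2-hydroxypropan-2-yl)-5-methylhex-4-en-1-yl]-5,7-bis(methoxymethoxy)-2-[2,4,6-tris(methoxymethoxy)phenyl]-2,3-dihydro-4H-chromen-4-one | CC(C)=CC[C@H](Cc1c(OCOC)cc(OCOC)c2c1O[C@H](c1c(OCOC)cc(OCOC)cc1OCOC)CC2=O)C(C)(C)O | intermediate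
23 | (2S)-5,7-dihydroxy-8-[(2R)-2-(2-hydroxypropan-2-yl)-5-methylhex-4-en-1-yl]-2-(2,4,6-trihydroxyphenyl)-2,3-dihydro-4H-chromen-4-one | CC(C)=CC[C@H](Cc1c(O)cc(O)c2c1O[C@H](c1c(O)cc(O)cc1O)CC2=O)C(C)(C)O | target

**Step count and risks**

Total steps: 9. Longest linear sequence: 8 (steps 1–6, 8, 9 from 5,7-dihydroxycoumarin); step 7 is a one-step branch.

The three steps most likely to fail:

Step 6. O-acylation of the phenoxide or of the tertiary alcohol may compete with C-acylation, and the magnesium halide with acetyl chloride may attack the MOM ethers. The fallback sets out from 16 and comes back at 18. Phenol 16 is ortho-formylated with MgCl2, Et3N and paraformaldehyde in MeCN at reflux, where the magnesium phenoxide delivers formaldehyde only to the free ortho carbon, to give 2-hydroxy-3-[(2R)-2-(2-hydroxypropan-2-yl)-5-methylhex-4-en-1-yl]-4,6-bis(methoxymethoxy)benzaldehyde F1. Excess MeMgBr in THF at −78 °C adds to the aldehyde to give the benzylic alcohol 2-(1-hydroxyethyl)-6-[(2R)-2-(2-hydroxypropan-2-yl)-5-methylhex-4-en-1-yl]-3,5-bis(methoxymethoxy)phenol F2, whose new carbinol centre is irrelevant. MnO2 in CH2Cl2 then oxidises only this benzylic alcohol to ketone 18.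

Step 8. The electron-rich, doubly ortho-substituted aldehyde condenses slowly, the chalcone–flavanone equilibrium may lie on the chalcone side with this ring B, and 22 and its C2 epimer may be hard to resolve. The fallback sets out from 18 and 20 and comes back at 22. The trilithium salt of 18 (LiN(i-Pr)2, 3.3 equiv, THF, −78 °C) is added to 20 to give the aldol 3-hydroxy-1-{2-hydroxy-3-[(2R)-2-(2-hydroxypropan-2-yl)-5-methylhex-4-en-1-yl]-4,6-bis(methoxymethoxy)phenyl}-3-[2,4,6-tris(methoxymethoxy)phenyl]propan-1-one F3 as both carbinol epimers. An intramolecular Mitsunobu etherification (PPh3, DIAD, THF, 0 °C) through the free 2'-phenol then closes ring C irreversibly to 22 and its C2 epimer (2R)-8-[(2R)-2-(2-hydroxypropan-2-yl)-5-methylhex-4-en-1-yl]-5,7-bis(methoxymethoxy)-2-[2,4,6-tris(methoxymethoxy)phenyl]-2,3-dihydro-4H-chromen-4-one F4, which are separated as in step 8. No chalcone–flavanone equilibrium has to be driven, and any chalcone formed by elimination is returned to the buffered reflux.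

Step 9. Protic acid can cyclise the tertiary alcohol onto the neighbouring 7-OH to a 2,2-dimethylchromane, and can ionise the benzylic C2–O bond next to the very electron-rich ring B, which would scramble C2. The fallback sets out from 22 and comes back at 23. Treatment of 22 with TMSOTf and 2,2'-bipyridyl in CH2Cl2 at 0 °C silylates the tertiary alcohol and converts each aryl MOM ether into the aryl silyl ether without any Brønsted acid, giving (2S)-8-[(2R)-5-methyl-2-(2-trimethylsilyloxypropan-2-yl)hex-4-en-1-yl]-5,7-bis(trimethylsilyloxy)-2-[2,4,6-tris(trimethylsilyloxy)phenyl]-2,3-dihydro-4H-chromen-4-one F5. Stirring F5 in THF–water at rt hydrolyses all six Si–O bonds to 23.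

**Further compounds**

F1 | step 6 | 2-hydroxy-3-[(2R)-2-(2-hydroxypropan-2-yl)-5-methylhex-4-en-1-yl]-4,6-bis(methoxymethoxy)benzaldehyde | CC(C)=CC[C@H](Cc1c(O)c(C=O)c(OCOC)cc1OCOC)C(C)(C)O
F2 | step 6 | 2-(1-hydroxyethyl)-6-[(2R)-2-(2-hydroxypropan-2-yl)-5-methylhex-4-en-1-yl]-3,5-bis(methoxymethoxy)phenol (both carbinol epimers) | CC(C)=CC[C@H](Cc1c(O)c(C(C)O)c(OCOC)cc1OCOC)C(C)(C)O
F3 | step 8 | 3-hydroxy-1-{2-hydroxy-3-[(2R)-2-(2-hydroxypropan-2-yl)-5-methylhex-4-en-1-yl]-4,6-bis(methoxymethoxy)phenyl}-3-[2,4,6-tris(methoxymethoxy)phenyl]propan-1-one (both carbinol epimers) | CC(C)=CC[C@H](Cc1c(O)c(C(=O)CC(O)c2c(OCOC)cc(OCOC)cc2OCOC)c(OCOC)cc1OCOC)C(C)(C)O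
F4 | step 8 | (2R)-8-[(2R)-2-(2-hydroxypropan-2-yl)-5-methylhex-4-en-1-yl]-5,7-bis(methoxymethoxy)-2-[2,4,6-tris(methoxymethoxy)phenyl]-2,3-dihydro-4H-chromen-4-one (C2 epimer of 22) | CC(C)=CC[C@H](Cc1c(OCOC)cc(OCOC)c2c1O[C@@H](c1c(OCOC)cc(OCOC)cc1OCOC)CC2=O)C(C)(C)O
F5 | step 9 | (2S)-8-[(2R)-5-methyl-2-(2-trimethylsilyloxypropan-2-yl)hex-4-en-1-yl]-5,7-bis(trimethylsilyloxy)-2-[2,4,6-tris(trimethylsilyloxy)phenyl]-2,3-dihydro-4H-chromen-4-one | CC(C)=CC[C@H](Cc1c(O[Si](C)(C)C)cc(O[Si](C)(C)C)c2c1O[C@H](c1c(O[Si](C)(C)C)cc(O[Si](C)(C)C)cc1O[Si](C)(C)C)CC2=O)C(C)(C)O[Si](C)(C)C
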